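**Retrosynthetic overview**

1. Tetralone numbering is used: C1 ketone carbon, C2, C3 (carbinol), C4, ring-fusion carbons C4a and C8a, C5 (pyranone), C6 (phenyl), C8 (OH). Ring A is the benzene ring, ring B the hydroxy-cyclohexanone ring, ring C the pyranone.
2. Ring C is disconnected last, to a C5 aldehyde plus 2,2,6-trimethyl-4H-1,3-dioxin-4-one (vinylogous aldol, oxidation, thermal acylketene cyclization).
3. Ring B is disconnected at C1–C2 and C4–C4a, to (R)-epichlorohydrin and a ring A piece carrying C1 as a 1,3-dithiane on C8a and bromine on C4a. This one-flask [3+3] annulation also brings in the C3 stereocenter and the masked ketone.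
4. Enabling feature: in ring B the carbinol carbon C3 lies between two methylenes, C2 (bonded to the carbonyl carbon C1) and C4 (bonded to the arene carbon C4a). C2–C3(O)–C4 is therefore the skeleton of epichlorohydrin, and C1 and C4a, 1,3-related through C8a of ring A, can both be made carbanionic (C1 as a 2-lithio-1,3-dithiane, C4a as an aryllithium from C–Br), so neither new bond touches the stereocenter.
5. Ring A is bought as 1-(benzyloxy)-3,5-dibromobenzene and dressed by two deprotonations and one site-selective Suzuki–Miyaura coupling. Order of ring formation: A (present), B (step 5), C (step 9).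

Key step: step 5

Remark: organolithium species formed in the flask are drawn as monomers with covalent C–Li or O–Li bonds; compounds 1, 7, 10 and 17 are taken as catalogue chemicals.

**Step 1**
Reactants: 1 1-(benzyloxy)-3,5-dibromobenzene
Product: 3 5-(benzyloxy)-1,3-dibromo-2-(methoxymethyl)benzene, via aryllithium 2 (not isolated)
Conditions: LiN(i-Pr)2, THF, −78 °C; ClCH2OCH3, −78 °C → rt
Reagents that add atoms: chloromethyl methyl ether, COCCl
Why: Directed deprotonation followed by SN2 alkylation: the C–H between the two bromines is the most acidic site of 1, aryllithium 2 is stable at −78 °C, and the reactive α-chloro ether alkylates it; no stereocenter is formed.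

**Step 2**
Reactants: 3 5-(benzyloxy)-1,3-dibromo-2-(methoxymethyl)benzene
Product: 6 6-(benzyloxy)-2,4-dibromo-3-(methoxymethyl)benzaldehyde, via aryllithium 4 (not isolated), via hemiaminal alkoxide 5 (not isolated)
Conditions: LiN(i-Pr)2, THF, −78 °C; DMF, −78 °C; 1 M HCl
Reagents that add atoms: N,N-dimethylformamide, CN(C)C=O
Why: Directed ortho-lithiation and formylation with DMF: the two remaining ring C–H bonds of 3 are equivalent and each is acidified by an ortho bromine and the ortho benzyloxy group, so a single aldehyde should result when hemiaminal 5 collapses on acidic work-up.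

**Step 3**
Reactants: 6 6-(benzyloxy)-2,4-dibromo-3-(methoxymethyl)benzaldehyde; 7 phenylboronic acid
Product: 8 6-(benzyloxy)-2-bromo-3-(methoxymethyl)-4-phenylbenzaldehyde
Conditions: Pd(PPh3)4 (3 mol%), Na2CO3, toluene/EtOH/H2O, 80 °C
Reagents that add atoms: none
Why: Site-selective Suzuki–Miyaura coupling: oxidative addition of zerovalent palladium should prefer the bromide para to the formyl group, which has one ortho substituent, over the bromide wedged between the formyl and methoxymethyl groups, so only the future C6 is arylated and the future C4a keeps its bromine.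

**Step 4**
Reactants: 8 6-(benzyloxy)-2-bromo-3-(methoxymethyl)-4-phenylbenzaldehyde
Product: 9 2-[6-(benzyloxy)-2-bromo-3-(methoxymethyl)-4-phenylphenyl]-1,3-dithiane
Conditions: HS(CH2)3SH, BF3·OEt2 (0.2 equiv), CH2Cl2, 0 °C
Reagents that add atoms: propane-1,3-dithiol, SCCCS
Why: Lewis-acid-catalysed dithioacetalization turns the aldehyde carbon (future C1) into a 1,3-dithiane, the acyl-anion equivalent needed for the key step; low temperature and substoichiometric BF3·OEt2 should leave the benzyl and methyl ethers intact.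

**Step 5**
Reactants: 9 2-[6-(benzyloxy)-2-bromo-3-(methoxymethyl)-4-phenylphenyl]-1,3-dithiane; 10 (R)-epichlorohydrin
Product: 15 (3'S)-8'-(benzyloxy)-3'-[(tert-butyldimethylsilyl)oxy]-5'-(methoxymethyl)-6'-phenyl-3',4'-dihydro-2'H-spiro[1,3-dithiane-2,1'-naphthalene], via lithiodithiane 11 (not isolated), via chlorohydrin alkoxide 12 (not isolated), via chlorohydrin silyl ether 13 (not isolated), via aryllithium 14 (not isolated)
Conditions: LiN(i-Pr)2 (1.1 equiv), THF, −30 °C; 10, −78 → −25 °C; TBSOTf (1.1 equiv), −78 °C; t-BuLi (3.3 equiv), −78 → 0 °C; H2O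
Reagents that add atoms: tert-butyldimethylsilyl trifluoromethanesulfonate, CC(C)(C)[Si](C)(C)OS(=O)(=O)C(F)(F)F
Why: LiN(i-Pr)2 removes only the dithiane C–H of 9 (it does not exchange the bromide and no ring C–H lies next to it), carbanion 11 opens (R)-epichlorohydrin at its unsubstituted epoxide carbon (C1–C2 bond, alkoxide 12), TBSOTf caps the alkoxide as 13, Br–Li exchange with t-BuLi (the first equivalent reconverts i-Pr2NH to the amide) gives aryllithium 14, and 14 displaces the primary chloride (C4–C4a bond) to close ring B. The closest known reactions are the Corey–Seebach opening of enantiopure epichlorohydrin by 2-lithio-1,3-dithianes and the Parham cycloalkylation of ortho-lithiated (ω-haloalkyl)benzenes to tetralins. Ring B closes in the 6-exo-tet mode, helped by the fully substituted dithiane carbon in the tether. The only stereocenter, C3, comes from 10 and no bond to it is made or broken; because C1 enters at the former epoxide CH2 and C4a at the former CH2Cl, the (R)-reagent gives the (S)-product (the descriptor changes because the ranks of the two CH2 groups swap, not through inversion). The step needs control over which end of the three-carbon unit meets which nucleophile and over 6-exo against 5-exo closure; both are secured by the order of events, since the aryl nucleophile does not exist until the oxygen is silylated, so no epoxide can re-form and the aryllithium finds only the CH2Cl carbon. The dithiane delivers C1 at the ketone oxidation level, and the silyl ether needed later is installed in the same flask.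

**Step 6**
Reactants: 15 (3'S)-8'-(benzyloxy)-3'-[(tert-butyldimethylsilyl)oxy]-5'-(methoxymethyl)-6'-phenyl-3',4'-dihydro-2'H-spiro[1,3-dithiane-2,1'-naphthalene]
Product: 16 (3'S)-8'-(benzyloxy)-3'-[(tert-butyldimethylsilyl)oxy]-6'-phenyl-3',4'-dihydro-2'H-spiro[1,3-dithiane-2,1'-naphthalene]-5'-carbaldehyde
Conditions: DDQ (1.5 equiv), CH2Cl2/pH 7 phosphate buffer, 0 °C
Reagents that add atoms: water, O
Why: DDQ oxidation of a para-alkoxybenzylic ether (the hydride abstraction that cleaves para-methoxybenzyl ethers): the C5 methoxymethyl group is para to the C8 benzyloxy group, so hydride loss gives an oxocarbenium ion that water converts into the aldehyde and methanol, while the buffered two-phase medium at 0 °C should spare the dithioketal and the silyl ether.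

**Step 7**
Reactants: 16 the C5 aldehyde from step 6; 17 2,2,6-trimethyl-4H-1,3-dioxin-4-one
Product: 19 6-{2-[(3'S)-8'-(benzyloxy)-3'-[(tert-butyldimethylsilyl)oxy]-6'-phenyl-3',4'-dihydro-2'H-spiro[1,3-dithiane-2,1'-naphthalen]-5'-yl]-2-hydroxyethyl}-2,2-dimethyl-4H-1,3-dioxin-4-one (both carbinol epimers), via lithium dienolate 18 (not isolated)
Conditions: 17, LiN(i-Pr)2, THF, −78 °C; then 16, −78 °C; AcOH
Reagents that add atoms: none
Why: Vinylogous aldol addition: lithium dienolate 18 adds through its γ-carbon to the hindered, non-enolizable aldehyde 16 while C1 is still masked, so no ketone is present for the basic reagent to enolize; the new carbinol center forms as a mixture that is erased in step 8.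

**Step 8**
Reactants: 19 the δ-hydroxy dioxinone from step 7
Product: 21 (S)-8-(benzyloxy)-3-[(tert-butyldimethylsilyl)oxy]-5-[2-(2,2-dimethyl-4-oxo-4H-1,3-dioxin-6-yl)acetyl]-6-phenyl-3,4-dihydronaphthalen-1(2H)-one, via keto dithioketal 20 (not isolated)
Conditions: Dess–Martin periodinane (4 equiv), NaHCO3, CH2Cl2/MeCN/H2O, 0 °C → rt
Reagents that add atoms: water, O
Why: Dess–Martin oxidation used twice in one flask: the periodinane oxidizes the benzylic alcohol to aryl ketone 20 and, in the wet medium, oxidizes sulfur so that the dithioketal is hydrolysed to the C1 ketone; both are known uses of the reagent, and the silyl and benzyl ethers are inert to it.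

**Step 9**
Reactants: 21 the diketone from step 8
Product: 23 (S)-8-(benzyloxy)-3-[(tert-butyldimethylsilyl)oxy]-5-(4-hydroxy-2-oxo-2H-pyran-6-yl)-6-phenyl-3,4-dihydronaphthalen-1(2H)-one, via acylketene 22 (not isolated)
Conditions: toluene, 110 °C
Reagents that add atoms: none
Why: Thermal retro-[4+2] fragmentation of the dioxinone releases acetone and acylketene 22, and the enol oxygen of the aryl ketone adds to the ketene to close the 4-hydroxy-2-pyranone (ring C) under neutral conditions that should not eliminate the β-silyloxy ketone.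

**Step 10**
Reactants: 23 the silyl-protected pyranone from step 9
Product: 24 (S)-8-(benzyloxy)-3-hydroxy-5-(4-hydroxy-2-oxo-2H-pyran-6-yl)-6-phenyl-3,4-dihydronaphthalen-1(2H)-one
Conditions: HF·pyridine, pyridine/THF, 0 °C → rt
Reagents that add atoms: none
Why: Fluoride-mediated cleavage of the secondary silyl ether with buffered HF·pyridine, a weakly acidic reagent chosen because basic fluoride sources could trigger E1cB loss of the C3 oxygen and aromatization of ring B.

**Step 11**
Reactants: 24 the benzyl ether from step 10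
Product: 25 wailupemycin F
Conditions: H2 (1 atm), Pd/C, EtOAc, rt
Reagents that add atoms: none
Why: Catalytic hydrogenolysis of the aryl benzyl ether should be much faster than hydrogenation of the pyranone or the aryl ketone if stopped after one equivalent of hydrogen; the C3 stereocenter is not involved.

**Compound list**

1 | 1-(benzyloxy)-3,5-dibromobenzene | Brc1cc(Br)cc(OCc2ccccc2)c1 | starting material
2 | [4-(benzyloxy)-2,6-dibromophenyl]lithium | [Li]c1c(Br)cc(OCc2ccccc2)cc1Br | intermediate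
3 | 5-(benzyloxy)-1,3-dibromo-2-(methoxymethyl)benzene | COCc1c(Br)cc(OCc2ccccc2)cc1Br | intermediate
4 | [6-(benzyloxy)-2,4-dibromo-3-(methoxymethyl)phenyl]lithium | COCc1c(Br)c([Li])c(OCc2ccccc2)cc1Br | intermediate
5 | lithium [6-(benzyloxy)-2,4-dibromo-3-(methoxymethyl)phenyl](dimethylamino)methanolate | CN(C)C(O[Li])c1c(Br)c(COC)c(Br)cc1OCc1ccccc1 | intermediate
6 | 6-(benzyloxy)-2,4-dibromo-3-(methoxymethyl)benzaldehyde | O=Cc1c(Br)c(COC)c(Br)cc1OCc1ccccc1 | intermediate
7 | phenylboronic acid | OB(O)c1ccccc1 | starting material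
8 | 6-(benzyloxy)-2-bromo-3-(methoxymethyl)-4-phenylbenzaldehyde | O=Cc1c(Br)c(COC)c(-c2ccccc2)cc1OCc1ccccc1 | intermediate
9 | 2-[6-(benzyloxy)-2-bromo-3-(methoxymethyl)-4-phenylphenyl]-1,3-dithiane | COCc1c(Br)c(C2SCCCS2)c(OCc2ccccc2)cc1-c1ccccc1 | intermediate
10 | (R)-epichlorohydrin, (R)-2-(chloromethyl)oxirane | ClC[C@H]1CO1 | starting material
11 | {2-[6-(benzyloxy)-2-bromo-3-(methoxymethyl)-4-phenylphenyl]-1,3-dithian-2-yl}lithium | COCc1c(Br)c(C2([Li])SCCCS2)c(OCc2ccccc2)cc1-c1ccccc1 | intermediate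
12 | lithium (R)-1-chloro-3-{2-[6-(benzyloxy)-2-bromo-3-(methoxymethyl)-4-phenylphenyl]-1,3-dithian-2-yl}propan-2-olate | ClC[C@H](O[Li])CC1(SCCCS1)c1c(Br)c(COC)c(-c2ccccc2)cc1OCc1ccccc1 | intermediate
13 | tert-butyl({(2R)-1-chloro-3-{2-[6-(benzyloxy)-2-bromo-3-(methoxymethyl)-4-phenylphenyl]-1,3-dithian-2-yl}propan-2-yl}oxy)dimethylsilane | ClC[C@H](O[Si](C)(C)C(C)(C)C)CC1(SCCCS1)c1c(Br)c(COC)c(-c2ccccc2)cc1OCc1ccccc1 | intermediate
14 | [3-(benzyloxy)-2-(2-{(2R)-2-[(tert-butyldimethylsilyl)oxy]-3-chloropropyl}-1,3-dithian-2-yl)-6-(methoxymethyl)-5-phenylphenyl]lithium | ClC[C@H](O[Si](C)(C)C(C)(C)C)CC1(SCCCS1)c1c([Li])c(COC)c(-c2ccccc2)cc1OCc1ccccc1 | intermediate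
15 | (3'S)-8'-(benzyloxy)-3'-[(tert-butyldimethylsilyl)oxy]-5'-(methoxymethyl)-6'-phenyl-3',4'-dihydro-2'H-spiro[1,3-dithiane-2,1'-naphthalene] | CC(C)(C)[Si](C)(C)O[C@H]1Cc2c(COC)c(-c3ccccc3)cc(OCc3ccccc3)c2C2(C1)SCCCS2 | intermediate
16 | (3'S)-8'-(benzyloxy)-3'-[(tert-butyldimethylsilyl)oxy]-6'-phenyl-3',4'-dihydro-2'H-spiro[1,3-dithiane-2,1'-naphthalene]-5'-carbaldehyde | CC(C)(C)[Si](C)(C)O[C@H]1Cc2c(C=O)c(-c3ccccc3)cc(OCc3ccccc3)c2C2(C1)SCCCS2 | intermediate
17 | 2,2,6-trimethyl-4H-1,3-dioxin-4-one | CC1=CC(=O)OC(C)(C)O1 | starting material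
18 | lithium 2,2-dimethyl-6-methylidene-6H-1,3-dioxin-4-olate (lithium dienolate of 17) | C=C1C=C(O[Li])OC(C)(C)O1 | intermediate
19 | 6-{2-[(3'S)-8'-(benzyloxy)-3'-[(tert-butyldimethylsilyl)oxy]-6'-phenyl-3',4'-dihydro-2'H-spiro[1,3-dithiane-2,1'-naphthalen]-5'-yl]-2-hydroxyethyl}-2,2-dimethyl-4H-1,3-dioxin-4-one (both carbinol epimers) | CC(C)(C)[Si](C)(C)O[C@H]1Cc2c(C(O)CC3=CC(=O)OC(C)(C)O3)c(-c3ccccc3)cc(OCc3ccccc3)c2C2(C1)SCCCS2 | intermediate
20 | 6-{2-[(3'S)-8'-(benzyloxy)-3'-[(tert-butyldimethylsilyl)oxy]-6'-phenyl-3',4'-dihydro-2'H-spiro[1,3-dithiane-2,1'-naphthalen]-5'-yl]-2-oxoethyl}-2,2-dimethyl-4H-1,3-dioxin-4-one | CC(C)(C)[Si](C)(C)O[C@H]1Cc2c(C(=O)CC3=CC(=O)OC(C)(C)O3)c(-c3ccccc3)cc(OCc3ccccc3)c2C2(C1)SCCCS2 | intermediate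
21 | (S)-8-(benzyloxy)-3-[(tert-butyldimethylsilyl)oxy]-5-[2-(2,2-dimethyl-4-oxo-4H-1,3-dioxin-6-yl)acetyl]-6-phenyl-3,4-dihydronaphthalen-1(2H)-one | CC(C)(C)[Si](C)(C)O[C@H]1Cc2c(C(=O)CC3=CC(=O)OC(C)(C)O3)c(-c3ccccc3)cc(OCc3ccccc3)c2C(=O)C1 | intermediate
22 | (S)-5-{8-(benzyloxy)-3-[(tert-butyldimethylsilyl)oxy]-1-oxo-6-phenyl-1,2,3,4-tetrahydronaphthalen-5-yl}-3,5-dioxopent-1-en-1-one (acylketene) | CC(C)(C)[Si](C)(C)O[C@H]1Cc2c(C(=O)CC(=O)C=C=O)c(-c3ccccc3)cc(OCc3ccccc3)c2C(=O)C1 | intermediate
23 | (S)-8-(benzyloxy)-3-[(tert-butyldimethylsilyl)oxy]-5-(4-hydroxy-2-oxo-2H-pyran-6-yl)-6-phenyl-3,4-dihydronaphthalen-1(2H)-one | CC(C)(C)[Si](C)(C)O[C@H]1Cc2c(-c3cc(O)cc(=O)o3)c(-c3ccccc3)cc(OCc3ccccc3)c2C(=O)C1 | intermediate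
24 | (S)-8-(benzyloxy)-3-hydroxy-5-(4-hydroxy-2-oxo-2H-pyran-6-yl)-6-phenyl-3,4-dihydronaphthalen-1(2H)-one | O[C@H]1Cc2c(-c3cc(O)cc(=O)o3)c(-c3ccccc3)cc(OCc3ccccc3)c2C(=O)C1 | intermediate
25 | wailupemycin F, (S)-3,8-dihydroxy-5-(4-hydroxy-2-oxo-2H-pyran-6-yl)-6-phenyl-3,4-dihydronaphthalen-1(2H)-one | O=C1C[C@@H](O)Cc2c1c(O)cc(-c1ccccc1)c2-c1cc(O)cc(=O)o1 | target

**Step count and risks**

Total steps: 11. Longest linear sequence: 11 steps (1 → 25).

Steps most likely to fail:

1. Step 5. The hindered dithiane carbanion may be formed or alkylated incompletely, and alkoxide 12 may close to an epoxide before it is silylated, which would open a 5-exo pathway for the aryllithium. Fallback: the two bond formations are reversed and separated. Setting out from 9, Br–Li exchange (t-BuLi, THF, −78 °C, faster than removal of the dithiane proton) and BF3·OEt2-promoted opening of (S)-epichlorohydrin (ClC[C@@H]1CO1) at the epoxide CH2 by the aryllithium should give (S)-1-chloro-3-[3-(benzyloxy)-2-(1,3-dithian-2-yl)-6-(methoxymethyl)-5-phenylphenyl]propan-2-ol F1. Silylation (TBSOTf, 2,6-lutidine) gives its tert-butyldimethylsilyl ether F2. n-BuLi then deprotonates the dithiane, and intramolecular Corey–Seebach alkylation at the CH2Cl carbon (6-exo-tet, with the bulky carbanion as ring-closing nucleophile) returns to the route at 15.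

2. Step 6. DDQ may oxidize the dithioketal sulfur in competition with the benzylic ether. Fallback: the order of unmasking is changed. Setting out from 15, PhI(OCOCF3)2 in aqueous MeCN removes the dithiane to give (S)-8-(benzyloxy)-3-[(tert-butyldimethylsilyl)oxy]-5-(methoxymethyl)-6-phenyl-3,4-dihydronaphthalen-1(2H)-one F3. DDQ in wet 1,2-dichloroethane with warming, now without sulfur present, oxidizes the benzylic ether to (S)-4-(benzyloxy)-7-[(tert-butyldimethylsilyl)oxy]-5-oxo-2-phenyl-5,6,7,8-tetrahydronaphthalene-1-carbaldehyde F4. Because the β-silyloxy ketone would not tolerate the lithium dienolate, the side chain is added by a BF3·OEt2-mediated vinylogous Mukaiyama aldol reaction at −78 °C with 2,2-dimethyl-6-methylidene-4-(trimethylsilyloxy)-6H-1,3-dioxine F5 (from 17, LiN(i-Pr)2 and Me3SiCl), giving (3S)-8-(benzyloxy)-3-[(tert-butyldimethylsilyl)oxy]-5-[2-(2,2-dimethyl-4-oxo-4H-1,3-dioxin-6-yl)-1-hydroxyethyl]-6-phenyl-3,4-dihydronaphthalen-1(2H)-one F6. Oxidation of F6 with Dess–Martin periodinane returns to the route at 21.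

3. Step 11. The pyranone C=C bond or the aryl ketone may be reduced in competition with O-benzyl hydrogenolysis. Fallback: the benzyl group is removed by a Lewis acid while the C3 oxygen is still silylated. Setting out from 23, BCl3 with pentamethylbenzene as cation scavenger (CH2Cl2, −78 °C) should give (S)-3-[(tert-butyldimethylsilyl)oxy]-8-hydroxy-5-(4-hydroxy-2-oxo-2H-pyran-6-yl)-6-phenyl-3,4-dihydronaphthalen-1(2H)-one F7. HF·pyridine then removes the silyl ether and returns to the route at 25.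

**Further compounds**

F1 | step 5 | (S)-1-chloro-3-[3-(benzyloxy)-2-(1,3-dithian-2-yl)-6-(methoxymethyl)-5-phenylphenyl]propan-2-ol | ClC[C@@H](O)Cc1c(COC)c(-c2ccccc2)cc(OCc2ccccc2)c1C1SCCCS1
F2 | step 5 | tert-butyl({(2S)-1-chloro-3-[3-(benzyloxy)-2-(1,3-dithian-2-yl)-6-(methoxymethyl)-5-phenylphenyl]propan-2-yl}oxy)dimethylsilane | ClC[C@@H](O[Si](C)(C)C(C)(C)C)Cc1c(COC)c(-c2ccccc2)cc(OCc2ccccc2)c1C1SCCCS1
F3 | step 6 | (S)-8-(benzyloxy)-3-[(tert-butyldimethylsilyl)oxy]-5-(methoxymethyl)-6-phenyl-3,4-dihydronaphthalen-1(2H)-one | CC(C)(C)[Si](C)(C)O[C@H]1Cc2c(COC)c(-c3ccccc3)cc(OCc3ccccc3)c2C(=O)C1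
F4 | step 6 | (S)-4-(benzyloxy)-7-[(tert-butyldimethylsilyl)oxy]-5-oxo-2-phenyl-5,6,7,8-tetrahydronaphthalene-1-carbaldehyde | CC(C)(C)[Si](C)(C)O[C@H]1Cc2c(C=O)c(-c3ccccc3)cc(OCc3ccccc3)c2C(=O)C1
F5 | step 6 | 2,2-dimethyl-6-methylidene-4-(trimethylsilyloxy)-6H-1,3-dioxine | C=C1C=C(O[Si](C)(C)C)OC(C)(C)O1
F6 | step 6 | (3S)-8-(benzyloxy)-3-[(tert-butyldimethylsilyl)oxy]-5-[2-(2,2-dimethyl-4-oxo-4H-1,3-dioxin-6-yl)-1-hydroxyethyl]-6-phenyl-3,4-dihydronaphthalen-1(2H)-one (both carbinol epimers) | CC(C)(C)[Si](C)(C)O[C@H]1Cc2c(C(O)CC3=CC(=O)OC(C)(C)O3)c(-c3ccccc3)cc(OCc3ccccc3)c2C(=O)C1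
F7 | step 11 | (S)-3-[(tert-butyldimethylsilyl)oxy]-8-hydroxy-5-(4-hydroxy-2-oxo-2H-pyran-6-yl)-6-phenyl-3,4-dihydronaphthalen-1(2H)-one | CC(C)(C)[Si](C)(C)O[C@H]1Cc2c(-c3cc(O)cc(=O)o3)c(-c3ccccc3)cc(O)c2C(=O)C1
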